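| flask | starting material | reagent | remark | time |
|---|---|---|---|---|
| elm | 0.17 M | 1.2 equiv | run made earlier |  |
| larch | 0.12 M | 1.2 equiv | run made earlier |  |
| grey | 0.25 M | 1.20 equiv |  | 80 min |
| blue | 0.25 M | 0.400 equiv |  | 20 min |

- elm (time / min: single product / %, double product / %): 4.00: 16.9, 26.1; 12.0: 15.4, 35.4; 20.0: 13.8, 36.7; 30.0: 13.6, 36.5; 50.0: 12.0, 36.7
- larch (time / min: single product / %, double product / %): 4.00: 17.3, 21.0; 8.00: 16.4, 29.6; 15.0: 14.9, 34.9; 25.0: 14.5, 36.2; 50.0: 13.5, 36.6

(scatter of a reading: 0.3 percentage points)

- percentages count the starting material that a species holds: one side product counts as two

- the flask that ends with the higher share of single product in all that became single product or double product or side product, or "neither" when 2 percentage points or less lies between them (grey / blue / neither)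
- share of single product in all that became single product or double product or side product, grey
- share of single product in all that became single product or double product or side product, blue

**One scale.** I decided to set grey beside elm, since both carry the same equivalents of reagent, and to place them on one scale, the exposure E, meaning starting concentration times time. Elm at its last reading had 510 M·s, while grey at its end would have 1200 M·s, which is 2.35 times as much.

**Fade constant.** From 20.0 min to 50.0 min elm's double product read 36.7% and 36.7%, while its single product fell from 13.8% to 12.0%. Since a side product holds two, I took each lost single product to pair with one starting material, and, as a rough assumption of mine that the readings could not test, showing no starting material, I held that partner's fraction steady, so dm/dE = −fm integrated to m = p·exp(−fE), with m the fraction of the charge held as single product. Elm gave the fade constant f, 0.0274 M⁻¹ min⁻¹, the logarithmic loss of m per unit of exposure. Larch, read the same way from 15.0 min, gave 0.0235 M⁻¹ min⁻¹, close given the scatter of 0.3 percentage points.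

**Two endings.** Running elm back to zero exposure gave p = 15.1%. Each fraction lost from m should return doubled as side product, so I reckoned the share as m/(m + d + 2(p − m)), with d the double product. Elm's last reading gave 21.8%. Grey, with elm's double product, gave m = 8.76% and a share of 15.0%, lower than elm's through its greater exposure. Blue had no comparable run, so I ranked it without a number: its exposure was a quarter of grey's, on a third of grey's equivalents.

**The forecast.** It named blue, with 10.5% for grey and 40% for blue, reasoning that “Side product and double product together hold about 75–90%”. I agreed on the direction but differed on grey.

    starting material + reagent → single product + by-product (k = 1.80 M⁻¹ min⁻¹)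
    starting material + reagent → other mono adduct + by-product (k = 2.40 M⁻¹ min⁻¹)
    reagent + single product → double product + by-product (k = 3.10 M⁻¹ min⁻¹)
    reagent + other mono adduct → double product + by-product (k = 1.50 M⁻¹ min⁻¹)
    starting material + single product → side product (k = 0.170 M⁻¹ min⁻¹)
    2 starting material → self-condensation product (k = 0.0650 M⁻¹ min⁻¹)

**The result.** Grey ended at 18.6% and blue at 39.7%, so blue held the higher share, and my grey figure lay nearer than the forecast's. Grey's starting material fell from 9.70% at 40.0 min to 7.17% at 80.0 min, so the partner I had held steady was not steady. The neighbouring flask was grey at 0.062 M, with equivalents and time held, so its exposure was 298 M·s; the same fade constant put m at 13.2% and the share at 24.6%. That flask ended with 13.5% single product, 36.7% double product, 4.29% side product and a share of 24.7%.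

The readings come from a simulation from invented constants; noise was put on by code.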